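**Retrosynthetic overview**

1. Target 22 ⇐ benzyl ether 21 ⇐ 5-(p-tolylsulfanyl) lactone 20: after ring formation only the C5–S bond and the O-benzyl group remain to be hydrogenolysed.
2. 20 ⇐ amide 15 + (E)-alkenyl sulfoxide 11 in one operation: keteniminium formation, O-sulfonium [3,3]-sigmatropic rearrangement (C3–C4 bond, both stereocentres), then closure of the oxolan-2-one through the O1–C5 bond, O1 being the former sulfinyl oxygen.
3. Enabling feature: in the oxolan-2-one ring, C2(=O)–C3–C4–C5–O1 is a 1,4-dioxygenated butanoate whose C5 is an unsubstituted O-bearing CH2 next to stereocentre C4. C5 can therefore be carried at aldehyde level as a thionium carbon, C3–C4 is an acyl α-carbon/vinyl β-carbon bond, and C3 is epimerizable towards the trans arrangement.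
4. 11 ⇐ alkynyl sulfoxide 10 ⇐ arylpropyne 7 ⇐ aryl bromide 1 + propargyl bromide 4, with sulfur chirality from sulfinate 8; 15 ⇐ acid 12 + pyrrolidine 13.
5. Ring order: both benzene rings are bought; the oxolan-2-one, the only ring made, is closed in step 7.

Key step: step 7

Remark: C5 of 20 is expected as an epimer mixture and is drawn without configuration because step 8 erases it; whichever sulfinate antipode delivers the drawn enantiomer by chirality transfer in step 7 is used in step 4.

Step 1
Reactants: 1 4-bromo-2,6-dimethoxyphenol; 2 benzyl bromide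
Product: 3 2-(benzyloxy)-5-bromo-1,3-dimethoxybenzene
Conditions: K2CO3, DMF, 60 °C
Reagents that add atoms: none
Why: Williamson ether synthesis; O-alkylation of the phenoxide by benzyl bromide should be reliable even for the phenol flanked by two methoxy groups, and no stereocentre is involved.

Step 2
Reactants: 3 2-(benzyloxy)-5-bromo-1,3-dimethoxybenzene; 4 3-bromo-1-(trimethylsilyl)prop-1-yne
Product: 6 {3-[4-(benzyloxy)-3,5-dimethoxyphenyl]prop-1-yn-1-yl}trimethylsilane, via arylmagnesium bromide 5 (not isolated)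
Conditions: Mg, THF, reflux; then 4, CuBr·SMe2 (5 mol %), THF, 0 °C to rt
Reagents that add atoms: none
Why: Grignard formation followed by copper-catalysed SN2 coupling with the propargylic bromide; the silyl cap should block SN2' attack to the allene and mask the acidic alkyne C–H.

Step 3
Reactants: 6 {3-[4-(benzyloxy)-3,5-dimethoxyphenyl]prop-1-yn-1-yl}trimethylsilane
Product: 7 2-(benzyloxy)-1,3-dimethoxy-5-(prop-2-yn-1-yl)benzene
Conditions: K2CO3 (0.2 equiv), MeOH, 0 °C to rt, short reaction time
Reagents that add atoms: none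
Why: Base-catalysed methanolysis of the C(sp)–Si bond (protodesilylation); catalytic carbonate at low temperature should avoid propargyl-to-allenyl isomerization of the benzylic CH2.

Step 4
Reactants: 7 2-(benzyloxy)-1,3-dimethoxy-5-(prop-2-yn-1-yl)benzene; 8 menthyl 4-methylbenzenesulfinate (one antipode)
Product: 10 2-(benzyloxy)-1,3-dimethoxy-5-[3-(4-methylbenzenesulfinyl)prop-2-yn-1-yl]benzene, via alkynylmagnesium bromide 9 (not isolated)
Conditions: EtMgBr, THF, 0 °C to rt; then 8, toluene, −20 °C; sat. aq NH4Cl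
Reagents that add atoms: none
Why: Andersen sulfoxide synthesis; the alkynyl Grignard reagent should displace menthoxide from sulfur with clean inversion, which sets the sulfur stereocentre.

Step 5
Reactants: 10 2-(benzyloxy)-1,3-dimethoxy-5-[3-(4-methylbenzenesulfinyl)prop-2-yn-1-yl]benzene
Product: 11 2-(benzyloxy)-1,3-dimethoxy-5-[(2E)-3-(4-methylbenzenesulfinyl)prop-2-en-1-yl]benzene
Conditions: iBu2AlH (1.1 equiv), THF, −90 °C; aq potassium sodium tartrate (KNaC4H4O6)
Reagents that add atoms: none
Why: Anti-selective hydride reduction (hydroalumination–protonolysis) of a 1-alkynyl sulfoxide, a known route to (E)-1-alkenyl sulfoxides; sulfur is untouched.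

Step 6
Reactants: 12 3-(3,4,5-trimethoxyphenyl)propanoic acid; 13 pyrrolidine
Product: 15 1-(pyrrolidin-1-yl)-3-(3,4,5-trimethoxyphenyl)propan-1-one, via acyl imidazolide 14 (not isolated)
Conditions: 1,1'-carbonyldiimidazole, THF, rt; then 13, rt
Reagents that add atoms: none
Why: Amide coupling through the acyl imidazolide, a standard activation that should tolerate the electron-rich arene; no stereocentre is involved.

Step 7
Reactants: 15 1-(pyrrolidin-1-yl)-3-(3,4,5-trimethoxyphenyl)propan-1-one; 11 2-(benzyloxy)-1,3-dimethoxy-5-[(2E)-3-(4-methylbenzenesulfinyl)prop-2-en-1-yl]benzene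
Product: 20 (3R,4R)-4-{[4-(benzyloxy)-3,5-dimethoxyphenyl]methyl}-5-[(4-methylphenyl)sulfanyl]-3-[(3,4,5-trimethoxyphenyl)methyl]oxolan-2-one, via keteniminium triflate 16 (not isolated), via alkenyloxysulfonium triflate 17 (not isolated), via thionium triflate 18 (not isolated), via cyclic iminium ether triflate 19 (not isolated)
Conditions: 15 (1.3 equiv), 2-fluoropyridine (2.6 equiv), Tf2O (1.25 equiv), CH2Cl2, −78 to 0 °C, 15 min; then 11 (1.0 equiv, a single enantiomer, chosen to give the 3R,4R lactone), −78 °C to rt; then THF/H2O (acetate buffer, pH 4–5), rt; aq NaHCO3 work-up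
Reagents that add atoms: water, O
Why: Proposed new method: Tf2O/2-fluoropyridine should convert amide 15 into keteniminium 16, whose central carbon is attacked by the sulfinyl oxygen of 11 to give the alkenyloxysulfonium ketene N,O-acetal 17; a charge-accelerated [3,3]-sigmatropic rearrangement (C3–C4 formed, S–O broken) then gives thionium 18, the regenerated amide oxygen (the former sulfinyl oxygen) adds to the thionium carbon to give iminium ether 19, and hydrolysis at the iminium carbon releases pyrrolidine and lactone 20. The closest known reaction types are the lactonization of alkenyl sulfoxides with dichloroketene and the sulfonium [3,3] rearrangements of keteniminium–sulfoxide adducts; what is new is their union with an alkyl-substituted, amide-derived keteniminium that ends in lactone closure. The oxolanone ring closes by 5-exo-trig attack of oxygen on the C=S+ carbon, which forms the O1–C5 bond. C4 is set by chirality transfer from sulfur through a chair transition state with p-tolyl pseudo-equatorial (anti to the C=C bond) and the E-alkene placing its arylmethyl group equatorial, which with the chosen enantiomer of 11 leads to 4R; C3 follows from the E ketene N,O-acetal (sulfoxide adds anti to the arylmethyl group) in the same chair to give 3R, which is also the thermodynamically preferred trans arrangement, while C5 is uncontrolled and erased in step 8. The step needs sulfoxide O-attack on 16 to outrun Friedel–Crafts closure of the trimethoxyphenyl ring, and needs hydrolysis of 19 by C–N rather than C5–O cleavage; activation at low temperature with immediate sulfoxide addition should secure the first, and hydrolysis at pH 4–5, where the amine is expelled from the tetrahedral intermediate, the second.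

Step 8
Reactants: 20 (3R,4R)-4-{[4-(benzyloxy)-3,5-dimethoxyphenyl]methyl}-5-[(4-methylphenyl)sulfanyl]-3-[(3,4,5-trimethoxyphenyl)methyl]oxolan-2-one
Product: 21 (3R,4R)-4-{[4-(benzyloxy)-3,5-dimethoxyphenyl]methyl}-3-[(3,4,5-trimethoxyphenyl)methyl]oxolan-2-one
Conditions: Raney Ni (W-2), EtOH, rt
Reagents that add atoms: none
Why: Reductive desulfurization (C–S hydrogenolysis on nickel) should replace the C5–S bond of the O,S-acetal by C5–H under neutral conditions that leave C3, C4, the lactone and the methyl ethers untouched.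

Step 9
Reactants: 21 (3R,4R)-4-{[4-(benzyloxy)-3,5-dimethoxyphenyl]methyl}-3-[(3,4,5-trimethoxyphenyl)methyl]oxolan-2-one
Product: 22 (3R,4R)-4-[(4-hydroxy-3,5-dimethoxyphenyl)methyl]-3-[(3,4,5-trimethoxyphenyl)methyl]oxolan-2-one
Conditions: H2 (1 atm), Pd on carbon (10 wt %), EtOAc/EtOH, rt
Reagents that add atoms: none
Why: Catalytic hydrogenolysis of the benzyl aryl ether should free the phenol under neutral conditions, with the lactone, the methyl ethers and both stereocentres inert.

**Compound list**

1 | 4-bromo-2,6-dimethoxyphenol | COc1cc(Br)cc(OC)c1O | starting material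
2 | benzyl bromide | BrCc1ccccc1 | starting material
3 | 2-(benzyloxy)-5-bromo-1,3-dimethoxybenzene | COc1cc(Br)cc(OC)c1OCc1ccccc1 | intermediate
4 | 3-bromo-1-(trimethylsilyl)prop-1-yne | C[Si](C)(C)C#CCBr | starting material
5 | [4-(benzyloxy)-3,5-dimethoxyphenyl]magnesium bromide (formed in the flask) | COc1cc([Mg]Br)cc(OC)c1OCc1ccccc1 | intermediate
6 | {3-[4-(benzyloxy)-3,5-dimethoxyphenyl]prop-1-yn-1-yl}trimethylsilane | COc1cc(CC#C[Si](C)(C)C)cc(OC)c1OCc1ccccc1 | intermediate
7 | 2-(benzyloxy)-1,3-dimethoxy-5-(prop-2-yn-1-yl)benzene | COc1cc(CC#C)cc(OC)c1OCc1ccccc1 | intermediate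
8 | menthyl 4-methylbenzenesulfinate (one antipode of the crystalline diastereomer; drawn without its configuration, as is the sulfur of 10, 11 and 17) | CC(C)C1CCC(C)CC1OS(=O)c1ccc(C)cc1 | starting material
9 | {3-[4-(benzyloxy)-3,5-dimethoxyphenyl]prop-1-yn-1-yl}magnesium bromide (formed in the flask) | COc1cc(CC#C[Mg]Br)cc(OC)c1OCc1ccccc1 | intermediate
10 | 2-(benzyloxy)-1,3-dimethoxy-5-[3-(4-methylbenzenesulfinyl)prop-2-yn-1-yl]benzene | COc1cc(CC#CS(=O)c2ccc(C)cc2)cc(OC)c1OCc1ccccc1 | intermediate
11 | 2-(benzyloxy)-1,3-dimethoxy-5-[(2E)-3-(4-methylbenzenesulfinyl)prop-2-en-1-yl]benzene | COc1cc(C/C=C/S(=O)c2ccc(C)cc2)cc(OC)c1OCc1ccccc1 | intermediate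
12 | 3-(3,4,5-trimethoxyphenyl)propanoic acid | COc1cc(CCC(=O)O)cc(OC)c1OC | starting material
13 | pyrrolidine | C1CCNC1 | starting material
14 | 1-(1H-imidazol-1-yl)-3-(3,4,5-trimethoxyphenyl)propan-1-one (formed in the flask) | COc1cc(CCC(=O)n2ccnc2)cc(OC)c1OC | intermediate
15 | 1-(pyrrolidin-1-yl)-3-(3,4,5-trimethoxyphenyl)propan-1-one | COc1cc(CCC(=O)N2CCCC2)cc(OC)c1OC | intermediate
16 | 1-[3-(3,4,5-trimethoxyphenyl)prop-1-en-1-ylidene]pyrrolidin-1-ium triflate (formed in the flask) | COc1cc(CC=C=[N+]2CCCC2)cc(OC)c1OC.[O-]S(=O)(=O)C(F)(F)F | intermediate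
17 | {(1E)-3-[4-(benzyloxy)-3,5-dimethoxyphenyl]prop-1-en-1-yl}(4-methylphenyl){[(1E)-1-(pyrrolidin-1-yl)-3-(3,4,5-trimethoxyphenyl)prop-1-en-1-yl]oxy}sulfonium triflate (formed in the flask) | COc1cc(C/C=C/[S+](O/C(=C/Cc2cc(OC)c(OC)c(OC)c2)N2CCCC2)c2ccc(C)cc2)cc(OC)c1OCc1ccccc1.[O-]S(=O)(=O)C(F)(F)F | intermediate
18 | {(2R,3R)-2-{[4-(benzyloxy)-3,5-dimethoxyphenyl]methyl}-4-oxo-4-(pyrrolidin-1-yl)-3-[(3,4,5-trimethoxyphenyl)methyl]butylidene}(4-methylphenyl)sulfonium triflate (formed in the flask) | O=C(N1CCCC1)[C@H](Cc1cc(OC)c(OC)c(OC)c1)[C@@H](Cc1cc(OC)c(OCc2ccccc2)c(OC)c1)C=[S+]c1ccc(C)cc1.[O-]S(=O)(=O)C(F)(F)F | intermediate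
19 | 1-[(3R,4R)-4-{[4-(benzyloxy)-3,5-dimethoxyphenyl]methyl}-5-[(4-methylphenyl)sulfanyl]-3-[(3,4,5-trimethoxyphenyl)methyl]oxolan-2-ylidene]pyrrolidin-1-ium triflate, C5 epimers (formed in the flask) | Cc1ccc(SC2OC(=[N+]3CCCC3)[C@H](Cc3cc(OC)c(OC)c(OC)c3)[C@H]2Cc2cc(OC)c(OCc3ccccc3)c(OC)c2)cc1.[O-]S(=O)(=O)C(F)(F)F | intermediate
20 | (3R,4R)-4-{[4-(benzyloxy)-3,5-dimethoxyphenyl]methyl}-5-[(4-methylphenyl)sulfanyl]-3-[(3,4,5-trimethoxyphenyl)methyl]oxolan-2-one, C5 epimers | Cc1ccc(SC2OC(=O)[C@H](Cc3cc(OC)c(OC)c(OC)c3)[C@H]2Cc2cc(OC)c(OCc3ccccc3)c(OC)c2)cc1 | intermediate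
21 | (3R,4R)-4-{[4-(benzyloxy)-3,5-dimethoxyphenyl]methyl}-3-[(3,4,5-trimethoxyphenyl)methyl]oxolan-2-one | COc1cc(C[C@H]2COC(=O)[C@@H]2Cc2cc(OC)c(OC)c(OC)c2)cc(OC)c1OCc1ccccc1 | intermediate
22 | (3R,4R)-4-[(4-hydroxy-3,5-dimethoxyphenyl)methyl]-3-[(3,4,5-trimethoxyphenyl)methyl]oxolan-2-one | COc1cc(C[C@H]2COC(=O)[C@@H]2Cc2cc(OC)c(OC)c(OC)c2)cc(OC)c1O | target

**Step count and risks**

Total steps: 9. Longest linear sequence: 8 steps (steps 1, 2, 3, 4, 5, 7, 8, 9); step 6 is the one-step side branch.

Steps most likely to fail: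

Step 7 (proposed method). Several processes could divert it:
- the keteniminium could be captured intramolecularly by the trimethoxyphenyl ring (Friedel–Crafts) before the sulfoxide adds;
- the thionium could be captured by an arene instead of the amide oxygen;
- the iminium ether could open hydrolytically to a 4-oxo amide instead of releasing pyrrolidine;
- non-chair transition states could erode the transfer of chirality from sulfur;
- diastereocontrol at C3 could be incomplete, which would be corrected by base equilibration of 21 towards the favoured trans arrangement.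

The fallback uses only known reaction types. It sets out from 11 in its S form, made from 7 and (1S,2R,5S)-menthyl (R)-4-methylbenzenesulfinate by the methods of steps 4 and 5, and returns at 21. Dichloroketene F1, generated from trichloroacetyl chloride and Zn–Cu couple in Et2O, should react with this sulfoxide (F8) in the established [3,3] rearrangement–lactonization of alkenyl sulfoxides to give (4S)-4-{[4-(benzyloxy)-3,5-dimethoxyphenyl]methyl}-3,3-dichloro-5-[(4-methylphenyl)sulfanyl]oxolan-2-one F2. This has the same spatial sense at C4 as 20; the descriptor differs only because CCl2 outranks C5. Bu3SnH/AIBN in toluene at reflux should then remove both chlorine atoms and the arylsulfanyl group to give (4R)-4-{[4-(benzyloxy)-3,5-dimethoxyphenyl]methyl}oxolan-2-one F3. Deprotonation with LiN(SiMe3)2 in THF at −78 °C gives lithium (3R)-3-{[4-(benzyloxy)-3,5-dimethoxyphenyl]methyl}-2,3-dihydrofuran-5-olate F4, and alkylation with commercial 3,4,5-trimethoxybenzyl bromide anti to the C4 substituent should give 21, where the route is rejoined before step 9.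

Step 4. The propargylic, benzylic CH2 may undergo prototropic shift to an allenyl sulfoxide in the basic magnesium alkoxide medium, and sulfur configuration may erode through exchange at sulfur. The fallback attaches sulfur to an sp2 carbon nucleophile instead; it sets out from 7 and returns at 11, by-passing 10 and step 5. Hydroalumination of 7 with iBu2AlH in hexane at 50 °C should give the (E)-alkenyl(diisobutyl)alane F5. Iodinolysis (I2, THF, −50 °C) gives 2-(benzyloxy)-5-[(2E)-3-iodoprop-2-en-1-yl]-1,3-dimethoxybenzene F6. Iodine–lithium exchange (tBuLi, Et2O, −78 °C) gives the (E)-alkenyllithium F7, and its inverse addition to sulfinate 8 at −78 °C should give 11 with inversion at sulfur.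

Step 8. Desulfurization on nickel may be incomplete, may be accompanied by uncontrolled partial loss of the benzyl group, or may over-reduce the lactone. The fallback replaces surface hydrogenolysis by a homolytic chain reduction; it sets out from 20 and returns at 21. Bu3SnH/AIBN in toluene at reflux should cleave the C5–S bond of the O,S-acetal through the oxygen-stabilized C5 radical, leaving the benzyl ether intact for step 9.

**Further compounds**

F1 | step 7 | dichloroketene | ClC(Cl)=C=O
F2 | step 7 | (4S)-4-{[4-(benzyloxy)-3,5-dimethoxyphenyl]methyl}-3,3-dichloro-5-[(4-methylphenyl)sulfanyl]oxolan-2-one, C5 epimers | Cc1ccc(SC2OC(=O)C(Cl)(Cl)[C@H]2Cc2cc(OC)c(OCc3ccccc3)c(OC)c2)cc1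
F3 | step 7 | (4R)-4-{[4-(benzyloxy)-3,5-dimethoxyphenyl]methyl}oxolan-2-one | COc1cc(C[C@H]2COC(=O)C2)cc(OC)c1OCc1ccccc1
F4 | step 7 | lithium (3R)-3-{[4-(benzyloxy)-3,5-dimethoxyphenyl]methyl}-2,3-dihydrofuran-5-olate | COc1cc(C[C@H]2COC(O[Li])=C2)cc(OC)c1OCc1ccccc1
F8 | step 7 | 2-(benzyloxy)-1,3-dimethoxy-5-{(2E)-3-[(S)-4-methylbenzenesulfinyl]prop-2-en-1-yl}benzene | COc1cc(C/C=C/[S@](=O)c2ccc(C)cc2)cc(OC)c1OCc1ccccc1
F5 | step 4 | {(1E)-3-[4-(benzyloxy)-3,5-dimethoxyphenyl]prop-1-en-1-yl}bis(2-methylpropyl)alane | COc1cc(C/C=C/[Al](CC(C)C)CC(C)C)cc(OC)c1OCc1ccccc1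
F6 | step 4 | 2-(benzyloxy)-5-[(2E)-3-iodoprop-2-en-1-yl]-1,3-dimethoxybenzene | COc1cc(C/C=C/I)cc(OC)c1OCc1ccccc1
F7 | step 4 | {(1E)-3-[4-(benzyloxy)-3,5-dimethoxyphenyl]prop-1-en-1-yl}lithium | COc1cc(C/C=C/[Li])cc(OC)c1OCc1ccccc1
F0 | step 8 | none | none
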